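(The runs are simulated from invented constants.)

Time bought less and less in the violet flask: J rose from 49.9 % to 57.3 % between 60.0 min and 180 min, but only from 59.6 % to 61.6 % between 300 min and 480 min.

all flasks: X 1.6 M; Z 1.28 M; D 66 mM

| run | temperature | remark | time |
|---|---|---|---|
| violet | 110 °C | the very flask that is asked about, followed so far |  |
| teal | 116 °C | run made earlier |  |
| flask | 110 °C |  | 10 h |

| run | time / min | J / % | X / % |
|---|---|---|---|
| violet | 60.0 | 49.9 | 50.3 |
| violet | 180 | 57.3 | 43.2 |
| violet | 300 | 59.6 | 40.7 |
| violet | 480 | 61.6 | 38.3 |
| teal | 60.0 | 49.7 | 50.6 |
| teal | 180 | 56.1 | 43.9 |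
| teal | 300 | 59.1 | 41.7 |
| teal | 480 | 60.0 | 39.6 |

(each reading ± 0.3 percentage points)

- J that was removed still counts
- additions bring no volume worth counting

- Friday's: at 10 h add D, 100 % of the amount charged, then wait 3.0 h
- Saturday's: change nothing and wait 3.0 h more
- Wednesday's: at 10 h add Z, 50.0 % of the amount charged, then wait 3.0 h
- Thursday's: at 10 h raise the temperature by 25 K, then wait 3.0 h
- Monday's: at 10 h take out 90 % of the J then present, then wait 3.0 h

- J, in percent of the X first charged, at 10 h
- the remedy with the largest gain of J, or "none" below 2 percentage points (Friday's / Saturday's / Wednesday's / Thursday's / Monday's / none)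
- J present, with what was taken out counted in, in percent of the X first charged, after Saturday's
- J present, with what was taken out counted in, in percent of the X first charged, after Wednesday's

The X lost matched the J formed, so I took X and Z to go one for one, with Z as the limiting reagent and J capped at 80.0 %. I folded each reading into one pure number, the tally: the natural log of the share of X left over the share of Z left. If the rate goes as [X][Z] times the working [D], the tally climbs with [D] and the running down of X and Z drops out. It read 0.284 at 60.0 min and 0.515 at 480 min, which is 3 doublings of the time, so I called 0.0772 the rung: the tally gained per doubling of the time. A steady rung means that [D] loses one more halving with each doubling, as when D dies in pairs.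

I tested it at 300 min, where the rung gave 0.463 and the reading gave 0.453. But the teal flask, at 116 °C, gave a rung of 0.0668, smaller than violet's, so one number served one temperature.

Counting on in the violet flask, I got a tally of 0.540 at 10 h, which means J of 62.5 %. Saturday's wait raised the tally to 0.570, or J of 63.5 %.

The forecast gave 62.4 % (61.8 % to 63.2 %) for now, 63.3 % (62.4 % to 64.4 %) after Saturday's and 65.2 % (63.8 % to 66.8 %) after Wednesday's. It chose Friday's: “Fresh D restarts the reaction”. My 62.5 % and 63.5 % lay inside its first two ranges.

The flask gave 62.3 %, then 63.3 % after Saturday's and 65.3 % after Wednesday's. The best remedy was Friday's, with a gain of 8.5 percentage points.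

    X + Z + D → D + J (k = 0.0180 M⁻² s⁻¹, Ea = 39.0 kJ mol⁻¹)
    2 D → L (k = 0.0260 M⁻¹ s⁻¹, Ea = 62.0 kJ mol⁻¹)
    (constants at 110 °C)

J stood at 62.3 % and not 80.0 % in part through the pairing of D into L, acting together with the falling level of Z; the run without that pairing reached the higher figure. The flask's tally at 10 h was 0.534, and the rung carried it to J of 63.3 % after Saturday's, where the flask gave 63.3 %. I counted a halving of the charged D like a halving of the time. A neighbour flask charged with 0.017 M of D, about a quarter of the flask's, then sat 1.96 halvings behind, so the rung put its J at 56.0 %, and it stood at 56.2 %.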